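**Retrosynthetic overview**

1. Feature: the ten-membered carbocycle C1–C10 (C1 CH–O-methacrylate, C2 CH–OH, C3 CH–CH3, C4 furanone O–C=, C5 =CH, C6 C=O, C7 C(CH3)–O, C8 CH2, C9 lactone O–CH, C10 lactone CH) holds a carvone ring in C6–C7–C8–C9–C10–C1, with the three lactone carbons as the isopropenyl group on C10; C2–C5 are inserted between C1 and C6.
2. Endgame disconnections: C1 ester; C1/C2 diol from the E C1=C2 alkene; furanone from C7–OH adding to the C4=C5–C6=O enone, then dehydrogenation; lactone from C9–OH and the oxidised isopropenyl carbon C12.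
3. Key disconnection: C3–C4 is formed and C1–C6 cleaved in an anionic acetylenic oxy-Cope ring expansion of a 1-ethynyl-2-[(E)-propenyl]cyclohexanol.
4. Precursor from (S)-carvone: C12 hydroxylation, oxygenation at C9, carbonyl transposition from C8 to C6, hydroxyl-directed epoxidation (sets C7), alkenylation at C1, epoxide-directed ethynyl addition (sets C6), hydride opening.
5. Ring order: six-membered carvone ring (given), ten-membered ring (step 12), γ-lactone (step 14), furanone ring (step 15, unsaturated in step 16).

Key step: step 12

Remark: the C1–C13 labels above are used for all intermediates (C11 lactone α-carbon, C12 lactone carbonyl carbon, C13 exocyclic CH2). β is the ring face of the C9 oxygen and α the face of the C10 side chain.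
Remark: (S)-carvone is used because the C9 oxygen is put in at its α′ carbon and the carbonyl is then transposed; with this mapping its stereocentre becomes C10 with the target's configuration.
Remark: the isopropenyl methyl is carried as a MOM ether from step 3 on, so no allylic oxidation is needed on the ten-membered ring.
Assumption: commercial (E)-1-bromoprop-1-ene is geometrically pure.

**Route**

Step 1
Reactants: 1 (S)-carvone
Product: 2 (S)-5-(3-hydroxyprop-1-en-2-yl)-2-methylcyclohex-2-en-1-one (12-hydroxycarvone)
Conditions: SeO2 (cat.), t-BuOOH, CH2Cl2, rt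
Reagents that add atoms: tert-butyl hydroperoxide CC(C)(C)OO
Why: Riley-type allylic oxidation (ene reaction, then [2,3]-sigmatropic shift) should hydroxylate the methyl group of the electron-rich 1,1-disubstituted alkene and not the electron-poor enone, and it touches no stereocentre.

Step 2
Reactants: 2 12-hydroxycarvone
Product: 5 (5R,6R)-6-hydroxy-5-(3-hydroxyprop-1-en-2-yl)-2-methylcyclohex-2-en-1-one (C9 hydroxyl trans to the C10 side chain), via bis-silyl dienol ether 3 (not isolated), via bis-silyl siloxy ketone 4 (not isolated)
Conditions: LiN(i-Pr)2 (2.2 equiv), Me3SiCl, THF, −78 °C; mCPBA, NaHCO3, CH2Cl2, −20 °C; dilute HCl, THF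
Reagents that add atoms: mCPBA O=C(OO)c1cccc(Cl)c1
Why: Rubottom oxidation, in which the kinetic cross-conjugated silyl dienol ether is epoxidised on the face opposite the adjacent C10 side chain and rearranges to the α-silyloxy ketone, which sets the C9 oxygen trans to C10 as the lactone requires.

Step 3
Reactants: 5 diol
Product: 6 bis-MOM ether of 5 (OMOM at C9 and C12)
Conditions: MOMCl, i-Pr2NEt, CH2Cl2, 0 °C → rt
Reagents that add atoms: chloromethyl methyl ether COCCl
Why: Acetal formation (MOM protection) of both hydroxyls under amine base is routine and should leave the α-alkoxy ketone centre C9 in its trans arrangement.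

Step 4
Reactants: 6 bis-MOM enone
Product: 7 epoxy ketone (C8 ketone; C6–C7 β-epoxide, trans to the C10 side chain)
Conditions: H2O2 (30 %), NaOH (cat.), MeOH, 0 °C
Reagents that add atoms: hydrogen peroxide OO
Why: Weitz–Scheffer nucleophilic epoxidation, in which hydroperoxide adds axially to C6 on the face opposite the C10 side chain and the enolate closes the oxirane, so the C6 oxygen is set β and can later direct the C7 oxygen.

Step 5
Reactants: 7 epoxy ketone
Product: 9 allylic alcohol (C6 β-hydroxyl; C7=C8 alkene), via epoxy hydrazone 8 (not isolated)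
Conditions: N2H4·H2O, AcOH (cat.), MeOH, 0 °C → rt
Reagents that add atoms: none
Why: Wharton transposition, in which the epoxy hydrazone fragments with loss of N2, turns the carbonyl carbon C8 into an alkene CH and leaves the C6–O bond untouched, so oxygen moves to C6 with its β configuration retained.

Step 6
Reactants: 9 allylic alcohol
Product: 10 epoxy alcohol (C7–C8 β-epoxide cis to the C6 hydroxyl)
Conditions: VO(acac)2 (cat.), t-BuOOH, CH2Cl2, rt
Reagents that add atoms: tert-butyl hydroperoxide CC(C)(C)OO
Why: Hydroxyl-directed epoxidation of a cyclic allylic alcohol by the vanadium alkylperoxide should occur syn to the C6 hydroxyl and only at C7=C8, which sets the C7–O bond β (the R configuration of the target).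

Step 7
Reactants: 10 epoxy alcohol
Product: 11 epoxy ketone (C6 ketone; C7–C8 β-epoxide; C9 β-OMOM; C10 α side chain)
Conditions: Dess–Martin periodinane, NaHCO3, CH2Cl2, 0 °C → rt
Reagents that add atoms: none
Why: Dess–Martin oxidation of the secondary alcohol under buffered conditions should give the α,β-epoxy ketone without opening the oxirane or epimerising a centre.

Step 8
Reactants: 11 epoxy ketone; 12 (E)-1-bromoprop-1-ene
Product: 14 C1 β-[(E)-prop-1-enyl] epoxy ketone (propenyl trans to the C10 side chain), via lithium enolate 13 (not isolated)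
Conditions: LiN(SiMe3)2 (2.2 equiv), Pd2(dba)3 (2.5 mol %), P(t-Bu)3·HBF4 (6 mol %), THF, 0 °C → rt; AcOH quench, −78 °C
Reagents that add atoms: none
Why: Palladium-catalysed α-alkenylation of a ketone enolate, in which oxidative addition and reductive elimination keep the E geometry, C1 is the only enolisable position, and protonation of the product dienolate at C1 should place the propenyl group equatorial and trans to the C10 side chain.

Step 9
Reactants: 14 propenyl epoxy ketone; 15 ethynylmagnesium bromide
Product: 16 tertiary propargylic alcohol (C6 β-hydroxyl cis to the oxirane; C6 α-ethynyl trans to the propenyl group)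
Conditions: CeCl3, THF, −78 → −20 °C; aq. NH4Cl
Reagents that add atoms: none
Why: Cerium-mediated Grignard 1,2-addition (to suppress enolisation at C1), in which the acetylide should attack the face opposite both the metal-chelating epoxide oxygen and the β-propenyl group, so that the ethynyl group ends up trans to the propenyl group.

Step 10
Reactants: 16 epoxy alkynol
Product: 17 diol (C6 β-OH and C7 β-OH; C8 CH2)
Conditions: LiEt3BH (4 equiv), THF, 0 → 40 °C; H2O
Reagents that add atoms: none
Why: SN2 hydride opening of the trisubstituted epoxide at the less substituted carbon C8 leaves the C7–O bond and its configuration untouched and gives the tertiary C7 alcohol.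

Step 11
Reactants: 17 diol
Product: 18 1-ethynyl-2-[(E)-propenyl]cyclohexanol with OMOM at C7, C9 and C12 (oxy-Cope precursor)
Conditions: MOMCl, i-Pr2NEt, NaI (cat.), CH2Cl2, 0 → 35 °C
Reagents that add atoms: chloromethyl methyl ether COCCl
Why: MOM protection should occur at the C7 hydroxyl, which is equatorial and flanked by CH2 and CH3, in preference to the axial propargylic C6 hydroxyl between a quaternary and a tertiary carbon.

Step 12
Reactants: 18 oxy-Cope precursor
Product: 21 cyclodeca-2,5-dienone (C6 ketone; Z C4=C5; C3 methyl; E C1=C2), via potassium alkoxide 19 (not isolated), via potassium allenolate 20 (not isolated)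
Conditions: KH (1.2 equiv), 18-crown-6, THF, 0 °C → rt; inverse quench into AcOH/THF, −78 °C
Reagents that add atoms: none
Why: The C6 oxyanion of 19 weakens the C1–C6 bond and triggers a concerted [3,3]-sigmatropic shift through C4≡C5–C6–C1–C2=C3 that forms C3–C4, cleaves C1–C6 and gives allenolate 20, which is protonated at C5 on the side of H4 to give the cis enone; the closest known reaction type is the anionic acetylenic oxy-Cope ring expansion of 1-alkynyl-2-alkenylcyclohexanols to cyclodecenones. The ten-membered ring is closed by four-atom ring expansion of the six-membered ring, not by end-to-end cyclisation: the new bond forms between the gauche, equatorial ethynyl and propenyl groups of a chair as the ring bond breaks. The new C3 centre is controlled by the C1 configuration and the E propenyl geometry, because C4 must bond to the alkene face syn to the breaking C1–C6 bond, and with H1 eclipsing the alkene (allylic strain minimised) that face gives the target's C3 configuration together with an E C1=C2 bond. The step needs the two unsaturated groups trans-diequatorial, which the epoxide-directed addition of step 9 secures, and a single alkoxide at C6, which the C7 MOM ether secures (a free C7 alkoxide could add 5-endo to the alkyne). The cold inverse quench should prevent deprotonation at the doubly allylic C3 of the product.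

Step 13
Reactants: 21 cyclodecadienone
Product: 23 triol (free hydroxyls at C7, C9 and C12), via tris(bromomethyl) ether 22 (not isolated)
Conditions: Me2BBr, CH2Cl2, −78 °C; then THF, aq. NaHCO3
Reagents that add atoms: none
Why: Lewis-acid cleavage of MOM ethers with Me2BBr proceeds at −78 °C through bromomethyl ethers that hydrolyse on work-up, conditions under which the enone and the C3 centre should not enolise.

Step 14
Reactants: 23 triol
Product: 26 trans-fused α-methylene-γ-lactone (C9–O–C12) bearing the C7 hydroxy enone, via hydroxy enal 24 (not isolated), via lactol 25 (not isolated)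
Conditions: TEMPO (cat.), PhI(OAc)2, CH2Cl2, rt
Reagents that add atoms: none
Why: Oxoammonium-catalysed oxidative lactonisation, in which the primary allylic alcohol is oxidised in preference to the secondary and tertiary ones, the enal is captured by the C9 hydroxyl as a five-membered lactol and this is oxidised to the lactone, whose trans fusion is fixed by C9 and C10.

Step 15
Reactants: 26 hydroxy enone lactone
Product: 27 oxa-bridged tetrahydrofuran-3-one (C7–O–C4; either C4 epimer)
Conditions: camphor-10-sulfonic acid (cat.), CH2Cl2, rt
Reagents that add atoms: none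
Why: Acid-catalysed intramolecular oxa-Michael addition (5-endo-trig, feasible under acid because the protonated enone reacts as a hydroxyallyl cation) of the C7 hydroxyl to C4 closes the tetrahydrofuranone, and the new C4 centre is of no consequence because it becomes sp2 in step 16.

Step 16
Reactants: 27 tetrahydrofuranone
Product: 29 3(2H)-furanone lactone with the E C1=C2 alkene, via silyl enol ether 28 (not isolated)
Conditions: Me3SiOTf, Et3N, CH2Cl2, 0 °C; then Pd(OAc)2, MeCN, rt
Reagents that add atoms: none
Why: Saegusa–Ito oxidation, in which soft enolisation can only occur towards C5 and β-hydride elimination from the palladium enolate removes the C4 hydrogen to give the furanone.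

Step 17
Reactants: 29 furanone lactone
Product: 30 (1S,2S)-diol
Conditions: OsO4 (cat.), (DHQ)2PHAL (cat.), N-methylmorpholine N-oxide, acetone–H2O, 0 °C
Reagents that add atoms: N-methylmorpholine N-oxide C[N+]1([O-])CCOCC1; water O
Why: Osmium-catalysed syn-dihydroxylation should select the strained, electron-rich E C1=C2 alkene over the electron-poor methylene lactone and the push–pull furanone alkene, syn addition to the E alkene gives the threo C1/C2 relationship, and the (DHQ)2PHAL ligand (which gives S,S diols from E-1,2-dialkyl alkenes) is used to favour the 1S,2S face.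

Step 18
Reactants: 30 diol
Product: 31 CNP0195404.1 (target)
Conditions: methacrylic anhydride (1.1 equiv), Et3N, DMAP (cat.), CH2Cl2, −40 → 0 °C
Reagents that add atoms: methacrylic anhydride CC(=C)C(=O)OC(=O)C(C)=C
Why: DMAP-catalysed acyl transfer at low temperature should esterify the C1 hydroxyl, whose neighbour C10 is tied back in the lactone ring, faster than the C2 hydroxyl next to the methyl-bearing C3, under conditions that avoid acyl migration.

**Compound list**

1 | (S)-carvone | CC1=CC[C@@H](CC1=O)C(C)=C | starting material
2 | (S)-5-(3-hydroxyprop-1-en-2-yl)-2-methylcyclohex-2-en-1-one | CC1=CC[C@@H](CC1=O)C(=C)CO | intermediate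
3 | bis(trimethylsilyl) dienol ether of 2 | CC1=CC[C@H](C(=C)CO[Si](C)(C)C)C=C1O[Si](C)(C)C | intermediate
4 | C9 trimethylsilyloxy ketone, C12 silyl ether | CC1=CC[C@H](C(=C)CO[Si](C)(C)C)[C@@H](O[Si](C)(C)C)C1=O | intermediate
5 | (5R,6R)-6-hydroxy-5-(3-hydroxyprop-1-en-2-yl)-2-methylcyclohex-2-en-1-one | CC1=CC[C@H](C(=C)CO)[C@@H](O)C1=O | intermediate
6 | bis-MOM ether of 5 | CC1=CC[C@H](C(=C)COCOC)[C@@H](OCOC)C1=O | intermediate
7 | C8 ketone with C6–C7 β-epoxide | O1[C@H]2C[C@H](C(=C)COCOC)[C@@H](OCOC)C(=O)[C@@]12C | intermediate
8 | hydrazone of 7 | O1[C@H]2C[C@H](C(=C)COCOC)[C@@H](OCOC)C(=NN)[C@@]12C | intermediate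
9 | allylic alcohol, C6 β-OH, C7=C8 | O[C@H]1C[C@H](C(=C)COCOC)[C@@H](OCOC)C=C1C | intermediate
10 | epoxy alcohol, C7–C8 β-epoxide cis to C6–OH | O[C@H]1C[C@H](C(=C)COCOC)[C@@H](OCOC)[C@H]2O[C@@]12C | intermediate
11 | C6 ketone with C7–C8 β-epoxide | O=C1C[C@H](C(=C)COCOC)[C@@H](OCOC)[C@H]2O[C@@]12C | intermediate
12 | (E)-1-bromoprop-1-ene | C/C=C/Br | starting material
13 | lithium enolate of 11 | [Li+].[O-]C1=C[C@H](C(=C)COCOC)[C@@H](OCOC)[C@H]2O[C@@]12C | intermediate
14 | C1 β-[(E)-prop-1-enyl] epoxy ketone | O=C1[C@@H](/C=C/C)[C@H](C(=C)COCOC)[C@@H](OCOC)[C@H]2O[C@@]12C | intermediate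
15 | ethynylmagnesium bromide | C#C[Mg]Br | starting material
16 | C6 α-ethynyl β-hydroxy epoxide | C#C[C@]1(O)[C@@H](/C=C/C)[C@H](C(=C)COCOC)[C@@H](OCOC)[C@H]2O[C@@]12C | intermediate
17 | C6,C7 diol | C#C[C@]1(O)[C@@H](/C=C/C)[C@H](C(=C)COCOC)[C@@H](OCOC)C[C@@]1(C)O | intermediate
18 | oxy-Cope precursor, C7 OMOM | C#C[C@]1(O)[C@@H](/C=C/C)[C@H](C(=C)COCOC)[C@@H](OCOC)C[C@@]1(C)OCOC | intermediate
19 | potassium alkoxide of 18 | [K+].C#C[C@]1([O-])[C@@H](/C=C/C)[C@H](C(=C)COCOC)[C@@H](OCOC)C[C@@]1(C)OCOC | intermediate
20 | ten-membered potassium allenolate | [K+].[O-]C1=C=C[C@@H](C)/C=C/[C@H](C(=C)COCOC)[C@@H](OCOC)C[C@@]1(C)OCOC | intermediate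
21 | cyclodeca-2,5-dienone, Z C4=C5, E C1=C2 | O=C1/C=C\[C@@H](C)/C=C/[C@H](C(=C)COCOC)[C@@H](OCOC)C[C@@]1(C)OCOC | intermediate
22 | tris(bromomethyl) ether of the triol | O=C1/C=C\[C@@H](C)/C=C/[C@H](C(=C)COCBr)[C@@H](OCBr)C[C@@]1(C)OCBr | intermediate
23 | C7,C9,C12 triol | O=C1/C=C\[C@@H](C)/C=C/[C@H](C(=C)CO)[C@@H](O)C[C@@]1(C)O | intermediate
24 | C12 enal with C7 and C9 hydroxyls | O=C1/C=C\[C@@H](C)/C=C/[C@H](C(=C)C=O)[C@@H](O)C[C@@]1(C)O | intermediate
25 | lactol (C9–O–C12) | O=C1/C=C\[C@@H](C)/C=C/[C@@H]2C(=C)C(O)O[C@H]2C[C@@]1(C)O | intermediate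
26 | trans-fused α-methylene lactone, C7 hydroxy enone | O=C1/C=C\[C@@H](C)/C=C/[C@@H]2C(=C)C(=O)O[C@H]2C[C@@]1(C)O | intermediate
27 | oxa-bridged tetrahydrofuran-3-one | C[C@H]1/C=C/[C@@H]2C(=C)C(=O)O[C@H]2C[C@@]3(C)OC1CC3=O | intermediate
28 | trimethylsilyl enol ether of 27 | C[C@H]1/C=C/[C@@H]2C(=C)C(=O)O[C@H]2C[C@@]3(C)OC1C=C3O[Si](C)(C)C | intermediate
29 | 3(2H)-furanone lactone, E C1=C2 | C[C@H]1/C=C/[C@@H]2C(=C)C(=O)O[C@H]2C[C@@]3(C)OC1=CC3=O | intermediate
30 | (1S,2S)-diol | C[C@H]1[C@H](O)[C@@H](O)[C@@H]2C(=C)C(=O)O[C@H]2C[C@@]3(C)OC1=CC3=O | intermediate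
31 | CNP0195404.1 | C=C(C)C(=O)O[C@@H]1[C@@H](O)[C@H](C)C2=CC(=O)[C@@](C)(C[C@@H]3OC(=O)C(=C)[C@@H]13)O2 | target

**Summary**

Total step count: 18. Longest linear sequence: 18 steps (1 to 31); 12 and 15 are bought.

Steps most likely to fail:

Step 12. The alkoxide may lose acetylide by retro-addition faster than it rearranges, or the doubly allylic C3 position may be deprotonated after the enone is set free, which would scramble C3 or move the alkene into conjugation. The fallback sets out from 14 and comes back at 21 and uses the all-alkene anionic oxy-Cope. Vinylmagnesium bromide with CeCl3 is added to 14, again anti to the oxirane, to give vinyl carbinol F1. LiEt3BH opens the epoxide to diol F2, and MOMCl gives C7 MOM ether F3. With KH and 18-crown-6 this trans-1,2-dialkenylcyclohexanol should rearrange to ten-membered potassium enolate F4, which is trapped in the flask with Me3SiCl as silyl enol ether F5. Saegusa–Ito oxidation with Pd(OAc)2 then introduces the C4=C5 bond and should give 21, the cis enone being the less strained geometry in the ten-membered ring.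

Step 8. The lithium enolate of the α,β-epoxy ketone may collapse before it couples, either by Favorskii-type attack on the oxirane carbon or by opening of its vinyl-epoxide-like form by zerovalent palladium, and the β,γ-alkene may drift into conjugation in the basic medium. The fallback sets out from 11 and comes back at 14 and reverses the polarity at C1. Enolate 13 is silylated at −78 °C to silyl enol ether F6, and NBS gives α-bromo ketone F7. F7 is coupled without base, under NiCl2·glyme and a bis(oxazoline) ligand, with (E)-prop-1-enylzirconocene chloride F8, which is made by hydrozirconation of propyne with Cp2Zr(H)Cl. The E geometry is retained, and the C1 radical should be captured trans to the C10 side chain.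

Step 18. Discrimination between the two secondary hydroxyls may be poor or reversed, and the ester may migrate from one to the other. The fallback sets out from 30 and comes back at 31 and uses the reversed preference: if the C2 hydroxyl is the more reactive one, it is capped first with Et3SiCl and imidazole to give C2 triethylsilyl ether F9. The remaining C1 hydroxyl is esterified with methacrylic anhydride and DMAP to give silyl ether methacrylate F10, and HF·pyridine removes the silyl group under acidic conditions that do not move the ester.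

**Further compounds**

F1 | step 12 | C6 α-vinyl β-hydroxy epoxide | C=C[C@]1(O)[C@@H](/C=C/C)[C@H](C(=C)COCOC)[C@@H](OCOC)[C@H]2O[C@@]12C
F2 | step 12 | vinyl carbinol C6,C7 diol | C=C[C@]1(O)[C@@H](/C=C/C)[C@H](C(=C)COCOC)[C@@H](OCOC)C[C@@]1(C)O
F3 | step 12 | vinyl carbinol with C7 OMOM | C=C[C@]1(O)[C@@H](/C=C/C)[C@H](C(=C)COCOC)[C@@H](OCOC)C[C@@]1(C)OCOC
F4 | step 12 | ten-membered potassium enolate (C5=C6) | [K+].[O-]C1=CC[C@@H](C)/C=C/[C@H](C(=C)COCOC)[C@@H](OCOC)C[C@@]1(C)OCOC
F5 | step 12 | trimethylsilyl enol ether of the cyclodec-5-enone | C[Si](C)(C)OC1=CC[C@@H](C)/C=C/[C@H](C(=C)COCOC)[C@@H](OCOC)C[C@@]1(C)OCOC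
F6 | step 8 | trimethylsilyl enol ether of 11 | C[Si](C)(C)OC1=C[C@H](C(=C)COCOC)[C@@H](OCOC)[C@H]2O[C@@]12C
F7 | step 8 | C1 bromo epoxy ketone (either C1 epimer) | O=C1C(Br)[C@H](C(=C)COCOC)[C@@H](OCOC)[C@H]2O[C@@]12C
F8 | step 8 | (E)-prop-1-enylzirconocene chloride, Cp2Zr(Cl)CH=CHCH3 | C/C=C/[Zr](Cl)(C1C=CC=C1)C1C=CC=C1
F9 | step 18 | C2 triethylsilyl ether of 30 | C[C@H]1[C@H](O[Si](CC)(CC)CC)[C@@H](O)[C@@H]2C(=C)C(=O)O[C@H]2C[C@@]3(C)OC1=CC3=O
F10 | step 18 | C1 methacrylate, C2 triethylsilyl ether | C[C@H]1[C@H](O[Si](CC)(CC)CC)[C@@H](OC(=O)C(C)=C)[C@@H]2C(=C)C(=O)O[C@H]2C[C@@]3(C)OC1=CC3=O
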